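Assumption: bleochrin A has no stereocentre, so the compound asked for is the achiral molecule itself; stereocentres in intermediates are transient and left uncontrolled.

**Retrosynthetic overview**
1. Bleochrin A 21 comes from global O-debenzylation of tetrabenzyl ether 20.
2. Ring A of 20 is aromatised last, by dehydrative isoaromatization of aldol adduct 18; 18 comes from the new γ-selective vinylogous aldol of methyl vinylogous ester 17 with 4-(benzyloxy)benzaldehyde, which places the second benzyl group next to the methoxy carbon.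
3. 17 comes from O-methylation of the symmetric 2-benzyl-1,3-dione 16, itself made by reductive alkylation of dione 13 (first benzyl group, between the two oxygens).
4. Dione 13 (the six carbons of ring A) comes from Michael–Claisen annulation of enone 9 with dimethyl malonate; 9 comes from aryl bromide 5 by Heck reaction and Wittig olefination.
5. Ring B is bought (compound 1) and its diarylmethane is made by Grignard addition and ionic reduction. Ring order: ring B first, ring A carbocycle in step 6, ring A aromatic in step 10.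

**Route**

Step 1
Reactants: 1 2-bromo-4-hydroxybenzaldehyde
Product: 2 4-(benzyloxy)-2-bromobenzaldehyde
Conditions: BnBr, K2CO3, DMF, rt
Reagents that add atoms: benzyl bromide, BrCc1ccccc1
Why: Williamson ether synthesis (SN2 O-alkylation of the phenoxide) protects the ring B phenol as a benzyl ether that lasts to the final hydrogenolysis.

Step 2
Reactants: 2 4-(benzyloxy)-2-bromobenzaldehyde; 3 4-(benzyloxy)phenylmagnesium bromide
Product: 4 [4-(benzyloxy)-2-bromophenyl][4-(benzyloxy)phenyl]methanol (racemic)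
Conditions: THF, −20 to 0 °C; sat. aq NH4Cl
Reagents that add atoms: none
Why: Grignard 1,2-addition to the aldehyde is much faster than any exchange at the aryl bromide at this temperature, and the racemic carbinol centre is removed in step 3.

Step 3
Reactants: 4 [4-(benzyloxy)-2-bromophenyl][4-(benzyloxy)phenyl]methanol
Product: 5 4-(benzyloxy)-1-[4-(benzyloxy)benzyl]-2-bromobenzene
Conditions: Et3SiH, CF3CO2H, CH2Cl2, 0 °C
Reagents that add atoms: none
Why: Ionic hydrogenation, in which the benzhydryl cation stabilised by two p-alkoxyaryl groups is trapped by hydride from the silane while aryl benzyl ethers and the C–Br bond are untouched.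

Step 4
Reactants: 5 4-(benzyloxy)-1-[4-(benzyloxy)benzyl]-2-bromobenzene; 6 allyl alcohol (prop-2-en-1-ol)
Product: 7 3-{5-(benzyloxy)-2-[4-(benzyloxy)benzyl]phenyl}propanal
Conditions: Pd(OAc)2 (5 mol %), n-Bu4NCl, NaHCO3, DMF, 90 °C
Reagents that add atoms: none
Why: Heck reaction under Jeffery conditions, where oxidative addition of Ar–Br to zerovalent palladium, terminal arylation of the alkene and β-hydride elimination toward the carbinol give the enol and hence the saturated aldehyde.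

Step 5
Reactants: 7 3-{5-(benzyloxy)-2-[4-(benzyloxy)benzyl]phenyl}propanal; 8 1-(triphenylphosphoranylidene)propan-2-one
Product: 9 (E)-6-{5-(benzyloxy)-2-[4-(benzyloxy)benzyl]phenyl}hex-3-en-2-one
Conditions: CH2Cl2, 40 °C
Reagents that add atoms: none
Why: Wittig olefination with a stabilised ylide gives the E-enone cleanly (the geometry is lost in step 6).

Step 6
Reactants: 9 (E)-6-{5-(benzyloxy)-2-[4-(benzyloxy)benzyl]phenyl}hex-3-en-2-one; 10 dimethyl malonate
Product: 13 5-(2-{5-(benzyloxy)-2-[4-(benzyloxy)benzyl]phenyl}ethyl)cyclohexane-1,3-dione, via cyclic keto ester 11 (not isolated), via keto acid 12 (not isolated)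
Conditions: NaOMe, MeOH–THF, reflux; then 2 M aq NaOH, reflux; then aq HCl to pH 2, 70 °C
Reagents that add atoms: none
Why: Michael addition followed by intramolecular Claisen (Dieckmann-type) condensation, saponification and decarboxylation of the β-keto acid is the classic route to 5-substituted cyclohexane-1,3-diones and builds the six carbons of ring A; product 13 is achiral.

Step 7
Reactants: 13 5-(2-{5-(benzyloxy)-2-[4-(benzyloxy)benzyl]phenyl}ethyl)cyclohexane-1,3-dione; 14 4-(benzyloxy)benzaldehyde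
Product: 16 2-[4-(benzyloxy)benzyl]-5-(2-{5-(benzyloxy)-2-[4-(benzyloxy)benzyl]phenyl}ethyl)cyclohexane-1,3-dione, via alkylidene dione 15 (not isolated)
Conditions: diethyl 2,6-dimethyl-1,4-dihydropyridine-3,5-dicarboxylate (Hantzsch ester), L-proline (20 mol %), CH2Cl2, rt
Reagents that add atoms: none
Why: Organocatalytic three-component reductive alkylation, in which Knoevenagel condensation at C2 is followed by conjugate hydride transfer from the Hantzsch ester, puts the first benzyl group between the two carbonyls without O-alkylation or dialkylation.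

Step 8
Reactants: 16 2-[4-(benzyloxy)benzyl]-5-(2-{5-(benzyloxy)-2-[4-(benzyloxy)benzyl]phenyl}ethyl)cyclohexane-1,3-dione
Product: 17 2-[4-(benzyloxy)benzyl]-5-(2-{5-(benzyloxy)-2-[4-(benzyloxy)benzyl]phenyl}ethyl)-3-methoxycyclohex-2-en-1-one (racemic)
Conditions: MeOH, HC(OMe)3, TsOH·H2O (5 mol %), 50 °C
Reagents that add atoms: methanol, CO
Why: Acid-catalysed enol etherification (vinylogous ester formation) of a symmetric 2-substituted 1,3-dione can give only one constitutional isomer and differentiates the two oxygens, one of which is now the methoxy group of the target.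

Step 9
Reactants: 17 2-[4-(benzyloxy)benzyl]-5-(2-{5-(benzyloxy)-2-[4-(benzyloxy)benzyl]phenyl}ethyl)-3-methoxycyclohex-2-en-1-one; 14 4-(benzyloxy)benzaldehyde
Product: 18 2-[4-(benzyloxy)benzyl]-4-{[4-(benzyloxy)phenyl](hydroxy)methyl}-5-(2-{5-(benzyloxy)-2-[4-(benzyloxy)benzyl]phenyl}ethyl)-3-methoxycyclohex-2-en-1-one (racemic mixture of diastereomers)
Conditions: Al(O-2,6-Ph2C6H3)3 (3.3 equiv, made from AlMe3 and 2,6-diphenylphenol in PhMe, rt), 14 (1.5 equiv), PhMe, −78 °C; LiN(i-Pr)2 (2.3 equiv), THF, −78 °C; 1 M aq HCl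
Reagents that add atoms: none
Why: Proposed new method: aluminium tris(2,6-diphenylphenoxide) binds the carbonyl of 17 and of aldehyde 14 inside its aryl pocket, so the C6 protons next to the carbonyl (the normal kinetic Stork–Danheiser site) are shielded and the amide base removes the remote C4–H; the resulting linear dienolate, with C2 blocked, attacks the aluminium-activated aldehyde through C4 and forms the C4–CH(OH)Ar bond beside the methoxy-bearing carbon; the closest known reaction type is the bulky-aluminium-aryloxide-directed vinylogous aldol of enones and enoates, not yet shown for 3-alkoxycyclohex-2-enones; the new stereocentres are uncontrolled and are erased in step 10.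

Step 10
Reactants: 18 2-[4-(benzyloxy)benzyl]-4-{[4-(benzyloxy)phenyl](hydroxy)methyl}-5-(2-{5-(benzyloxy)-2-[4-(benzyloxy)benzyl]phenyl}ethyl)-3-methoxycyclohex-2-en-1-one
Product: 20 2,4-bis[4-(benzyloxy)benzyl]-5-(2-{5-(benzyloxy)-2-[4-(benzyloxy)benzyl]phenyl}ethyl)-3-methoxyphenol, via arylidene dienone 19 (not isolated)
Conditions: TsOH·H2O (10 mol %), 4 Å MS, PhMe, 70 °C
Reagents that add atoms: none
Why: Acid-catalysed E1 dehydration of the p-alkoxybenzylic alcohol gives push–pull dienone 19, which enolises toward C6 to a semibenzene and isoaromatizes by proton shift from C5 to the exocyclic carbon, so all stereocentres vanish, the ketone oxygen becomes the free phenol and the methoxy group ends up flanked by both benzyl groups.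

Step 11
Reactants: 20 2,4-bis[4-(benzyloxy)benzyl]-5-(2-{5-(benzyloxy)-2-[4-(benzyloxy)benzyl]phenyl}ethyl)-3-methoxyphenol
Product: 21 bleochrin A, 5-{2-[5-hydroxy-2-(4-hydroxybenzyl)phenyl]ethyl}-2,4-bis(4-hydroxybenzyl)-3-methoxyphenol
Conditions: H2 (1 atm), 10% Pd/C (palladium on carbon), EtOAc–MeOH, rt
Reagents that add atoms: none
Why: Catalytic hydrogenolysis cleaves the four aryl benzyl ethers, while the methyl ether and the diarylmethane C–C bonds are inert.

**Compound list**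
1 | 2-bromo-4-hydroxybenzaldehyde | O=Cc1ccc(O)cc1Br | starting material
2 | 4-(benzyloxy)-2-bromobenzaldehyde | O=Cc1ccc(OCc2ccccc2)cc1Br | intermediate
3 | 4-(benzyloxy)phenylmagnesium bromide | Br[Mg]c1ccc(OCc2ccccc2)cc1 | starting material
4 | [4-(benzyloxy)-2-bromophenyl][4-(benzyloxy)phenyl]methanol (racemic) | OC(c1ccc(OCc2ccccc2)cc1)c1ccc(OCc2ccccc2)cc1Br | intermediate
5 | 4-(benzyloxy)-1-[4-(benzyloxy)benzyl]-2-bromobenzene | Brc1cc(OCc2ccccc2)ccc1Cc1ccc(OCc2ccccc2)cc1 | intermediate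
6 | allyl alcohol (prop-2-en-1-ol) | C=CCO | starting material
7 | 3-{5-(benzyloxy)-2-[4-(benzyloxy)benzyl]phenyl}propanal | O=CCCc1cc(OCc2ccccc2)ccc1Cc1ccc(OCc2ccccc2)cc1 | intermediate
8 | 1-(triphenylphosphoranylidene)propan-2-one | CC(=O)C=P(c1ccccc1)(c1ccccc1)c1ccccc1 | starting material
9 | (E)-6-{5-(benzyloxy)-2-[4-(benzyloxy)benzyl]phenyl}hex-3-en-2-one | CC(=O)/C=C/CCc1cc(OCc2ccccc2)ccc1Cc1ccc(OCc2ccccc2)cc1 | intermediate
10 | dimethyl malonate | COC(=O)CC(=O)OC | starting material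
11 | methyl 6-(2-{5-(benzyloxy)-2-[4-(benzyloxy)benzyl]phenyl}ethyl)-2,4-dioxocyclohexane-1-carboxylate (racemic, diastereomer and enol mixture; not isolated) | COC(=O)C1C(=O)CC(=O)CC1CCc1cc(OCc2ccccc2)ccc1Cc1ccc(OCc2ccccc2)cc1 | intermediate
12 | 6-(2-{5-(benzyloxy)-2-[4-(benzyloxy)benzyl]phenyl}ethyl)-2,4-dioxocyclohexane-1-carboxylic acid (racemic, diastereomer and enol mixture; not isolated) | OC(=O)C1C(=O)CC(=O)CC1CCc1cc(OCc2ccccc2)ccc1Cc1ccc(OCc2ccccc2)cc1 | intermediate
13 | 5-(2-{5-(benzyloxy)-2-[4-(benzyloxy)benzyl]phenyl}ethyl)cyclohexane-1,3-dione (achiral) | O=C1CC(=O)CC(CCc2cc(OCc3ccccc3)ccc2Cc2ccc(OCc3ccccc3)cc2)C1 | intermediate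
14 | 4-(benzyloxy)benzaldehyde | O=Cc1ccc(OCc2ccccc2)cc1 | starting material
15 | 2-[4-(benzyloxy)benzylidene]-5-(2-{5-(benzyloxy)-2-[4-(benzyloxy)benzyl]phenyl}ethyl)cyclohexane-1,3-dione (racemic; not isolated) | O=C1CC(CCc2cc(OCc3ccccc3)ccc2Cc2ccc(OCc3ccccc3)cc2)CC(=O)C1=Cc1ccc(OCc2ccccc2)cc1 | intermediate
16 | 2-[4-(benzyloxy)benzyl]-5-(2-{5-(benzyloxy)-2-[4-(benzyloxy)benzyl]phenyl}ethyl)cyclohexane-1,3-dione (drawn as diketone; largely enolised, no lasting stereocentre) | O=C1CC(CCc2cc(OCc3ccccc3)ccc2Cc2ccc(OCc3ccccc3)cc2)CC(=O)C1Cc1ccc(OCc2ccccc2)cc1 | intermediate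
17 | 2-[4-(benzyloxy)benzyl]-5-(2-{5-(benzyloxy)-2-[4-(benzyloxy)benzyl]phenyl}ethyl)-3-methoxycyclohex-2-en-1-one (racemic) | COC1=C(Cc2ccc(OCc3ccccc3)cc2)C(=O)CC(CCc2cc(OCc3ccccc3)ccc2Cc2ccc(OCc3ccccc3)cc2)C1 | intermediate
18 | 2-[4-(benzyloxy)benzyl]-4-{[4-(benzyloxy)phenyl](hydroxy)methyl}-5-(2-{5-(benzyloxy)-2-[4-(benzyloxy)benzyl]phenyl}ethyl)-3-methoxycyclohex-2-en-1-one (racemic mixture of diastereomers) | COC1=C(Cc2ccc(OCc3ccccc3)cc2)C(=O)CC(CCc2cc(OCc3ccccc3)ccc2Cc2ccc(OCc3ccccc3)cc2)C1C(O)c1ccc(OCc2ccccc2)cc1 | intermediate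
19 | 2-[4-(benzyloxy)benzyl]-4-[4-(benzyloxy)benzylidene]-5-(2-{5-(benzyloxy)-2-[4-(benzyloxy)benzyl]phenyl}ethyl)-3-methoxycyclohex-2-en-1-one (racemic, alkene geometry unassigned; not isolated) | COC1=C(Cc2ccc(OCc3ccccc3)cc2)C(=O)CC(CCc2cc(OCc3ccccc3)ccc2Cc2ccc(OCc3ccccc3)cc2)C1=Cc1ccc(OCc2ccccc2)cc1 | intermediate
20 | 2,4-bis[4-(benzyloxy)benzyl]-5-(2-{5-(benzyloxy)-2-[4-(benzyloxy)benzyl]phenyl}ethyl)-3-methoxyphenol | COc1c(Cc2ccc(OCc3ccccc3)cc2)c(O)cc(CCc2cc(OCc3ccccc3)ccc2Cc2ccc(OCc3ccccc3)cc2)c1Cc1ccc(OCc2ccccc2)cc1 | intermediate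
21 | bleochrin A, 5-{2-[5-hydroxy-2-(4-hydroxybenzyl)phenyl]ethyl}-2,4-bis(4-hydroxybenzyl)-3-methoxyphenol (achiral) | COc1c(Cc2ccc(O)cc2)c(O)cc(CCc2cc(O)ccc2Cc2ccc(O)cc2)c1Cc1ccc(O)cc1 | target

**Step count and risks**
Total step count: 11. Longest linear sequence: 11 steps (1 to 21).

Three steps most likely to fail:

Step 9 (the proposed new method; the risk is deprotonation at C6 instead of C4, or no reaction of the hindered dienolate). The fallback uses known chemistry and sets out from 16. Benzyl alcohol with TsOH·H2O in toluene under Dean–Stark conditions gives 3-(benzyloxy)-2-[4-(benzyloxy)benzyl]-5-(2-{5-(benzyloxy)-2-[4-(benzyloxy)benzyl]phenyl}ethyl)cyclohex-2-en-1-one F2. Kinetic Stork–Danheiser alkylation at C6 (LiN(i-Pr)2, THF, −78 °C, then 4-(benzyloxy)benzyl bromide) gives 3-(benzyloxy)-2,6-bis[4-(benzyloxy)benzyl]-5-(2-{5-(benzyloxy)-2-[4-(benzyloxy)benzyl]phenyl}ethyl)cyclohex-2-en-1-one F3. Aerobic dehydrogenation (Pd(OCOCF3)2, 2-(dimethylamino)pyridine, TsOH, O2, DMSO, 80 °C) gives 3-(benzyloxy)-2,6-bis[4-(benzyloxy)benzyl]-5-(2-{5-(benzyloxy)-2-[4-(benzyloxy)benzyl]phenyl}ethyl)phenol F4, in which the free hydroxyl is the one flanked by both benzyl groups. MeI and K2CO3 in DMF give 1-(benzyloxy)-2,4-bis[4-(benzyloxy)benzyl]-5-(2-{5-(benzyloxy)-2-[4-(benzyloxy)benzyl]phenyl}ethyl)-3-methoxybenzene F5, and hydrogenolysis (H2, 10% Pd/C) of its five benzyl ethers comes back to the route at 21.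

Step 10 (the risk is hydrolysis of the enol ether by the water released, or cation side reactions). The fallback sets out from 18 and replaces the one-flask cationic pathway by a base-promoted elimination followed by metal-hydride alkene isomerization. MsCl and Et3N in CH2Cl2 at 0 °C give [4-(benzyloxy)phenyl]{3-[4-(benzyloxy)benzyl]-6-(2-{5-(benzyloxy)-2-[4-(benzyloxy)benzyl]phenyl}ethyl)-2-methoxy-4-oxocyclohex-2-en-1-yl}methyl methanesulfonate F6, which on addition of DBU eliminates (E1cB) to dienone 19, now isolated. RhCl3·3H2O (5 mol %) in EtOH at 80 °C then moves the exocyclic double bond into the ring by rhodium-hydride addition and elimination; the resulting cyclohexa-2,5-dienone tautomerises and the route is rejoined at 20.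

Step 4 (the risk is a sluggish or branched Heck reaction with the ortho-substituted aryl bromide). The fallback sets out from 5. Negishi coupling with (3-ethoxy-3-oxopropyl)zinc bromide (Pd(OAc)2, SPhos, THF, 50 °C) gives ethyl 3-{5-(benzyloxy)-2-[4-(benzyloxy)benzyl]phenyl}propanoate F1, and partial reduction with i-Bu2AlH in CH2Cl2 at −78 °C comes back to the route at 7.

Further compounds
F1 | step 4 | ethyl 3-{5-(benzyloxy)-2-[4-(benzyloxy)benzyl]phenyl}propanoate | CCOC(=O)CCc1cc(OCc2ccccc2)ccc1Cc1ccc(OCc2ccccc2)cc1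
F2 | step 9 | 3-(benzyloxy)-2-[4-(benzyloxy)benzyl]-5-(2-{5-(benzyloxy)-2-[4-(benzyloxy)benzyl]phenyl}ethyl)cyclohex-2-en-1-one (racemic) | O=C1CC(CCc2cc(OCc3ccccc3)ccc2Cc2ccc(OCc3ccccc3)cc2)CC(OCc2ccccc2)=C1Cc1ccc(OCc2ccccc2)cc1
F3 | step 9 | 3-(benzyloxy)-2,6-bis[4-(benzyloxy)benzyl]-5-(2-{5-(benzyloxy)-2-[4-(benzyloxy)benzyl]phenyl}ethyl)cyclohex-2-en-1-one (racemic mixture of diastereomers) | O=C1C(Cc2ccc(OCc3ccccc3)cc2)C(CCc2cc(OCc3ccccc3)ccc2Cc2ccc(OCc3ccccc3)cc2)CC(OCc2ccccc2)=C1Cc1ccc(OCc2ccccc2)cc1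
F4 | step 9 | 3-(benzyloxy)-2,6-bis[4-(benzyloxy)benzyl]-5-(2-{5-(benzyloxy)-2-[4-(benzyloxy)benzyl]phenyl}ethyl)phenol | Oc1c(Cc2ccc(OCc3ccccc3)cc2)c(OCc2ccccc2)cc(CCc2cc(OCc3ccccc3)ccc2Cc2ccc(OCc3ccccc3)cc2)c1Cc1ccc(OCc2ccccc2)cc1
F5 | step 9 | 1-(benzyloxy)-2,4-bis[4-(benzyloxy)benzyl]-5-(2-{5-(benzyloxy)-2-[4-(benzyloxy)benzyl]phenyl}ethyl)-3-methoxybenzene | COc1c(Cc2ccc(OCc3ccccc3)cc2)c(OCc2ccccc2)cc(CCc2cc(OCc3ccccc3)ccc2Cc2ccc(OCc3ccccc3)cc2)c1Cc1ccc(OCc2ccccc2)cc1
F6 | step 10 | [4-(benzyloxy)phenyl]{3-[4-(benzyloxy)benzyl]-6-(2-{5-(benzyloxy)-2-[4-(benzyloxy)benzyl]phenyl}ethyl)-2-methoxy-4-oxocyclohex-2-en-1-yl}methyl methanesulfonate (racemic mixture of diastereomers) | COC1=C(Cc2ccc(OCc3ccccc3)cc2)C(=O)CC(CCc2cc(OCc3ccccc3)ccc2Cc2ccc(OCc3ccccc3)cc2)C1C(OS(C)(=O)=O)c1ccc(OCc2ccccc2)cc1
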